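**Strategy.** The route rests on the aryl ether bond O1–C7a of the dihydrobenzofuran. In its benzene ring C7a lies para to C5, the carbon that bears the CH2 link to lactone C4. Held as a formyl group, C5 activates a C7a–F bond, so the alkoxide on C2 closes the dihydrofuran ring by intramolecular SNAr in one operation. The precursor is an open-chain anti homoallylic alcohol, made by enantioselective γ-arylallyltitanation of O-benzylvanillin with a fluoroarene derived from 5-allylvanillin; C3 is then corrected to trans by aldehyde epimerisation. The same allyltitanation builds the open 1,3-diol unit. Stobbe condensation, asymmetric hydrogenation and lactone enolate benzylation unite the halves.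

Key step: step 6

Remark: locants O1, C2, C3, C3a, C4–C7, C7a refer to the 2,3-dihydrobenzofuran; the facial sense of the (R,R)-TADDOL titanium reagent (Si face of the aldehyde) and of the (S,S)-Et-DuPhos rhodium catalyst (R acid) is assumed as stated, and the mirror-image ligand would be taken if either proved opposite.

**Route**

Step 1
Reactants: 1 vanillin
Product: 2 4-(allyloxy)-3-methoxybenzaldehyde
Conditions: allyl bromide, K2CO3, DMF, 60 °C
Reagents that add atoms: allyl bromide C=CCBr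
Why: Williamson ether synthesis of the phenoxide with a reactive allylic bromide should be clean.

Step 2
Reactants: 2 4-(allyloxy)-3-methoxybenzaldehyde
Product: 3 5-allylvanillin (3-allyl-4-hydroxy-5-methoxybenzaldehyde)
Conditions: N,N-diethylaniline, 200 °C
Reagents that add atoms: none
Why: Aromatic Claisen rearrangement should deliver the allyl group to C5, the only free ortho position, followed by tautomerisation to the phenol.

Step 3
Reactants: 3 5-allylvanillin
Product: 5 3-allyl-4-fluoro-5-methoxybenzaldehyde, via aryl fluorosulfate 4 (not isolated)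
Conditions: SO2F2, NMe4F, DMF, 25 → 80 °C
Reagents that add atoms: sulfuryl fluoride O=S(=O)(F)F; tetramethylammonium fluoride C[N+](C)(C)C.[F-]
Why: Deoxyfluorination of a phenol through its aryl fluorosulfate, in which fluoride displaces fluorosulfate by SNAr, should be favoured here by the para formyl group.

Step 4
Reactants: 5 3-allyl-4-fluoro-5-methoxybenzaldehyde
Product: 6 1-allyl-5-(dimethoxymethyl)-2-fluoro-3-methoxybenzene
Conditions: HC(OMe)3, p-TsOH (cat.), MeOH, 25 °C
Reagents that add atoms: trimethyl orthoformate COC(OC)OC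
Why: Acid-catalysed acetalisation masks the aldehyde for the carbanion chemistry of step 5.

Step 5
Reactants: 6 1-allyl-5-(dimethoxymethyl)-2-fluoro-3-methoxybenzene; 7 4-(benzyloxy)-3-methoxybenzaldehyde
Product: 9 3-{(1S,2R)-1-[4-(benzyloxy)-3-methoxyphenyl]-1-hydroxybut-3-en-2-yl}-4-fluoro-5-methoxybenzaldehyde, via acetal alcohol 8 (not isolated)
Conditions: s-BuLi, THF, −78 °C; CpTiCl[(4R,5R)-TADDOLate] (chloro(cyclopentadienyl)[(4R,5R)-2,2-dimethyl-α,α,α′,α′-tetraphenyl-1,3-dioxolane-4,5-dimethanolato]titanium), −78 → 0 °C; 7, −78 °C; aq. NH4F; then PPTS, acetone/H2O, 25 °C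
Reagents that add atoms: water O
Why: Enantioselective allyltitanation, in which lithiation of the allylic-benzylic CH2 and transmetalation give the (E)-γ-aryl allyltitanium, which should add through a chair six-membered transition state (anti from the E geometry) to the Si face of 7 under control of the TADDOL ligand (1S); mild acid then frees the formyl group.

Step 6
Reactants: 9 3-{(1S,2R)-1-[4-(benzyloxy)-3-methoxyphenyl]-1-hydroxybut-3-en-2-yl}-4-fluoro-5-methoxybenzaldehyde
Product: 10 (2S,3R)-2-[4-(benzyloxy)-3-methoxyphenyl]-7-methoxy-3-vinyl-2,3-dihydrobenzofuran-5-carbaldehyde (2,3-cis)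
Conditions: Cs2CO3, DMF, 60 °C
Reagents that add atoms: none
Why: Cs2CO3 generates a low concentration of the C1 alkoxide of the butenol chain, which adds to the fluorine-bearing carbon (future C7a) to give a Meisenheimer complex whose negative charge is delocalised onto C5 and into its formyl group, and loss of fluoride restores the arene with the new O1–C7a bond. The closest known reaction type is the intramolecular SNAr etherification of 2-(2-fluoroaryl)ethanols bearing a para acceptor to give 2,3-dihydrobenzofurans. The dihydrofuran ring closes in a five-membered, formally 5-exo-trig addition–elimination mode. No stereocentre is formed: the C–O bond at C2 and the C–C bonds at C3 are not touched, so the anti precursor is carried over with retention into the 2,3-cis product, whose C3 is corrected in step 7. The step needs chemoselective O-arylation without attack on the aldehyde or base-induced migration of the vinyl double bond; this is secured by the mild carbonate base, the non-enolisable aldehyde, the single fluoride placed ortho to the side chain and para to CHO, and the single free hydroxyl.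

Step 7
Reactants: 10 (2S,3R)-2-[4-(benzyloxy)-3-methoxyphenyl]-7-methoxy-3-vinyl-2,3-dihydrobenzofuran-5-carbaldehyde
Product: 13 (2S,3R)-2-[4-(benzyloxy)-3-methoxyphenyl]-3-(hydroxymethyl)-7-methoxy-2,3-dihydrobenzofuran-5-carbaldehyde (2,3-trans), via cis-dialdehyde 11 (not isolated), via trans-dialdehyde 12 (not isolated)
Conditions: O3, pyridine, CH2Cl2/MeOH, −78 °C; Me2S; aqueous wash; DBU, CH2Cl2, 25 °C; NaBH4, EtOH/CH2Cl2, −78 °C
Reagents that add atoms: ozone [O-][O+]=O
Why: Ozonolysis with reductive work-up cleaves the vinyl group, DBU should epimerise the benzylic α-formyl carbon C3 to the thermodynamically favoured 2,3-trans isomer (so any syn/anti mixture from step 5 converges on one isomer), and NaBH4 at low temperature should reduce the aliphatic aldehyde faster than the electron-rich aryl aldehyde.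

Step 8
Reactants: 13 (2S,3R)-2-[4-(benzyloxy)-3-methoxyphenyl]-3-(hydroxymethyl)-7-methoxy-2,3-dihydrobenzofuran-5-carbaldehyde
Product: 14 (2S,3R)-2-[4-(benzyloxy)-3-methoxyphenyl]-3-[(benzyloxymethoxy)methyl]-7-methoxy-2,3-dihydrobenzofuran-5-carbaldehyde
Conditions: BOMCl, iPr2NEt, Bu4NI, CH2Cl2, 40 °C
Reagents that add atoms: benzyl chloromethyl ether ClCOCc1ccccc1
Why: O-Alkylation with the chloromethyl ether under amine base protects the primary alcohol as an acetal-type ether that hydrogenolysis removes at the end.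

Step 9
Reactants: 14 (2S,3R)-2-[4-(benzyloxy)-3-methoxyphenyl]-3-[(benzyloxymethoxy)methyl]-7-methoxy-2,3-dihydrobenzofuran-5-carbaldehyde; 15 dimethyl succinate
Product: 16 (E)-4-{(2S,3R)-2-[4-(benzyloxy)-3-methoxyphenyl]-3-[(benzyloxymethoxy)methyl]-7-methoxy-2,3-dihydrobenzofuran-5-yl}-3-(methoxycarbonyl)but-3-enoic acid
Conditions: NaOMe, MeOH, reflux; then aq. HCl
Reagents that add atoms: none
Why: Stobbe condensation, in which the succinate enolate adds to the aldehyde and the paraconic ester intermediate opens by elimination, should give the (E)-alkylidene succinate half-ester.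

Step 10
Reactants: 16 (E)-alkylidene succinate half-ester
Product: 17 (3R)-4-{(2S,3R)-2-[4-(benzyloxy)-3-methoxyphenyl]-3-[(benzyloxymethoxy)methyl]-7-methoxy-2,3-dihydrobenzofuran-5-yl}-3-(methoxycarbonyl)butanoic acid
Conditions: [Rh(cod)((S,S)-Et-DuPhos)]BF4 (cat.), H2 (5 atm), MeOH, 25 °C
Reagents that add atoms: none
Why: Asymmetric hydrogenation of a β-aryl itaconate half-ester, in which chelation of carboxyl and alkene to the cationic rhodium bisphospholane complex lets the ligand choose the alkene face, should set the R centre without touching the benzyl-type ethers.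

Step 11
Reactants: 17 (3R)-succinate half-ester
Product: 19 (4R)-4-({(2S,3R)-2-[4-(benzyloxy)-3-methoxyphenyl]-3-[(benzyloxymethoxy)methyl]-7-methoxy-2,3-dihydrobenzofuran-5-yl}methyl)dihydrofuran-2(3H)-one, via hydroxy acid 18 (not isolated)
Conditions: KOH (1 equiv), EtOH; CaCl2, NaBH4, −10 → 25 °C; then 2 M HCl
Reagents that add atoms: none
Why: Ca(BH4)2 should reduce the methyl ester chemoselectively beside the carboxylate salt, and acidification closes the γ-lactone with the stereocentre untouched.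

Step 12
Reactants: 3 5-allylvanillin
Product: 20 3-allyl-4-(benzyloxy)-5-methoxybenzaldehyde
Conditions: BnBr, K2CO3, DMF, 25 °C
Reagents that add atoms: benzyl bromide BrCc1ccccc1
Why: Williamson benzylation of the phenoxide.

Step 13
Reactants: 20 3-allyl-4-(benzyloxy)-5-methoxybenzaldehyde
Product: 21 1-allyl-2-(benzyloxy)-5-(dimethoxymethyl)-3-methoxybenzene
Conditions: HC(OMe)3, p-TsOH (cat.), MeOH, 25 °C
Reagents that add atoms: trimethyl orthoformate COC(OC)OC
Why: Acid-catalysed acetalisation masks the aldehyde for the carbanion chemistry of step 14.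

Step 14
Reactants: 21 1-allyl-2-(benzyloxy)-5-(dimethoxymethyl)-3-methoxybenzene; 7 4-(benzyloxy)-3-methoxybenzaldehyde
Product: 22 (1S,2R)-1-[4-(benzyloxy)-3-methoxyphenyl]-2-[2-(benzyloxy)-5-(dimethoxymethyl)-3-methoxyphenyl]but-3-en-1-ol
Conditions: s-BuLi, THF, −78 °C; CpTiCl[(4R,5R)-TADDOLate], −78 → 0 °C; 7, −78 °C; aq. NH4F
Reagents that add atoms: none
Why: The same enantioselective allyltitanation as in step 5 (chair transition state, E-allyl gives anti, ligand-controlled Si-face attack gives 1S) should set both stereocentres of the open unit in the configuration of the target.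

Step 15
Reactants: 22 (1S,2R)-homoallylic alcohol
Product: 24 (1S,2S)-1-[4-(benzyloxy)-3-methoxyphenyl]-2-[2-(benzyloxy)-5-(dimethoxymethyl)-3-methoxyphenyl]propane-1,3-diol, via hydroxy aldehyde 23 (not isolated)
Conditions: O3, CH2Cl2/MeOH, −78 °C; NaBH4, −78 → 0 °C
Reagents that add atoms: ozone [O-][O+]=O
Why: Ozonolysis with direct borohydride work-up at low temperature should reduce the epimerisable β-hydroxy aldehyde before it can enolise, so the anti configuration is kept.

Step 16
Reactants: 24 (1S,2S)-1,3-diol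
Product: 26 4-(benzyloxy)-3-{(1S,2S)-1-[4-(benzyloxy)-3-methoxyphenyl]-1,3-bis(benzyloxymethoxy)propan-2-yl}-5-methoxybenzaldehyde, via bis-BOM acetal 25 (not isolated)
Conditions: BOMCl, iPr2NEt, Bu4NI, CH2Cl2, 40 °C; then 1 M HCl, THF, 0 °C
Reagents that add atoms: benzyl chloromethyl ether ClCOCc1ccccc1; water O
Why: Alkylation of both hydroxyls with the chloromethyl ether gives ethers removable by hydrogenolysis, and dilute acid should then hydrolyse only the far more labile aryl dimethyl acetal.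

Step 17
Reactants: 26 bis-BOM aldehyde
Product: 27 (4-(benzyloxy)-3-{(1S,2S)-1-[4-(benzyloxy)-3-methoxyphenyl]-1,3-bis(benzyloxymethoxy)propan-2-yl}-5-methoxyphenyl)methanol
Conditions: NaBH4, MeOH/THF, 0 °C
Reagents that add atoms: none
Why: Borohydride reduction of the aryl aldehyde to the benzylic alcohol.

Step 18
Reactants: 27 benzylic alcohol
Product: 28 2-(benzyloxy)-1-{(1S,2S)-1-[4-(benzyloxy)-3-methoxyphenyl]-1,3-bis(benzyloxymethoxy)propan-2-yl}-5-(bromomethyl)-3-methoxybenzene
Conditions: CBr4, PPh3, CH2Cl2, 0 °C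
Reagents that add atoms: carbon tetrabromide BrC(Br)(Br)Br
Why: The Appel reaction converts the primary benzylic alcohol into the bromide under neutral conditions that spare the acetal-type ethers.

Step 19
Reactants: 19 (4R)-lactone; 28 benzylic bromide
Product: 29 (3R,4R)-3-(4-(benzyloxy)-3-{(1S,2S)-1-[4-(benzyloxy)-3-methoxyphenyl]-1,3-bis(benzyloxymethoxy)propan-2-yl}-5-methoxybenzyl)-4-({(2S,3R)-2-[4-(benzyloxy)-3-methoxyphenyl]-3-[(benzyloxymethoxy)methyl]-7-methoxy-2,3-dihydrobenzofuran-5-yl}methyl)dihydrofuran-2(3H)-one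
Conditions: LiHMDS, THF, −78 °C; 28, DMPU, −78 → −30 °C
Reagents that add atoms: none
Why: Lactone enolate alkylation, in which the benzylic bromide approaches the lithium enolate anti to the C4 substituent, should set C3 as R in the 3,4-trans product.

Step 20
Reactants: 29 protected lactone
Product: 30 (3R,4R)-3-{3-[(1S,2S)-1,3-dihydroxy-1-(4-hydroxy-3-methoxyphenyl)propan-2-yl]-4-hydroxy-5-methoxybenzyl}-4-{[(2S,3R)-2-(4-hydroxy-3-methoxyphenyl)-3-(hydroxymethyl)-7-methoxy-2,3-dihydrobenzofuran-5-yl]methyl}dihydrofuran-2(3H)-one (CNP0186558.2)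
Conditions: H2 (1 atm), Pd(OH)2/C, EtOAc/EtOH, 25 °C
Reagents that add atoms: none
Why: Hydrogenolysis should cleave the three aryl benzyl ethers and the three benzyloxymethyl ethers (at their PhCH2–O bonds, the formaldehyde hemiacetals then collapsing), while neutral conditions spare the dihydrobenzofuran C2–O bond and the benzylic alcohol.

**Compound list**

1 | vanillin | COc1cc(C=O)ccc1O | starting material
2 | 4-(allyloxy)-3-methoxybenzaldehyde | C=CCOc1ccc(C=O)cc1OC | intermediate
3 | 5-allylvanillin (3-allyl-4-hydroxy-5-methoxybenzaldehyde) | C=CCc1cc(C=O)cc(OC)c1O | intermediate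
4 | 2-allyl-4-formyl-6-methoxyphenyl fluorosulfate | C=CCc1cc(C=O)cc(OC)c1OS(=O)(=O)F | intermediate (not isolated)
5 | 3-allyl-4-fluoro-5-methoxybenzaldehyde | C=CCc1cc(C=O)cc(OC)c1F | intermediate
6 | 1-allyl-5-(dimethoxymethyl)-2-fluoro-3-methoxybenzene | C=CCc1cc(C(OC)OC)cc(OC)c1F | intermediate
7 | 4-(benzyloxy)-3-methoxybenzaldehyde | COc1cc(C=O)ccc1OCc1ccccc1 | starting material
8 | (1S,2R)-1-[4-(benzyloxy)-3-methoxyphenyl]-2-[5-(dimethoxymethyl)-2-fluoro-3-methoxyphenyl]but-3-en-1-ol | COc1cc([C@@H](O)[C@H](C=C)c2cc(C(OC)OC)cc(OC)c2F)ccc1OCc1ccccc1 | intermediate (not isolated)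
9 | 3-{(1S,2R)-1-[4-(benzyloxy)-3-methoxyphenyl]-1-hydroxybut-3-en-2-yl}-4-fluoro-5-methoxybenzaldehyde | COc1cc([C@@H](O)[C@H](C=C)c2cc(C=O)cc(OC)c2F)ccc1OCc1ccccc1 | intermediate
10 | (2S,3R)-2-[4-(benzyloxy)-3-methoxyphenyl]-7-methoxy-3-vinyl-2,3-dihydrobenzofuran-5-carbaldehyde (cis) | O=Cc1cc(OC)c2c(c1)[C@@H](C=C)[C@@H](c1ccc(OCc3ccccc3)c(OC)c1)O2 | intermediate
11 | (2S,3R)-2-[4-(benzyloxy)-3-methoxyphenyl]-7-methoxy-2,3-dihydrobenzofuran-3,5-dicarbaldehyde (cis) | O=Cc1cc(OC)c2c(c1)[C@@H](C=O)[C@@H](c1ccc(OCc3ccccc3)c(OC)c1)O2 | intermediate (not isolated)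
12 | (2S,3S)-2-[4-(benzyloxy)-3-methoxyphenyl]-7-methoxy-2,3-dihydrobenzofuran-3,5-dicarbaldehyde (trans) | O=Cc1cc(OC)c2c(c1)[C@H](C=O)[C@@H](c1ccc(OCc3ccccc3)c(OC)c1)O2 | intermediate (not isolated)
13 | (2S,3R)-2-[4-(benzyloxy)-3-methoxyphenyl]-3-(hydroxymethyl)-7-methoxy-2,3-dihydrobenzofuran-5-carbaldehyde (trans) | O=Cc1cc(OC)c2c(c1)[C@H](CO)[C@@H](c1ccc(OCc3ccccc3)c(OC)c1)O2 | intermediate
14 | (2S,3R)-2-[4-(benzyloxy)-3-methoxyphenyl]-3-[(benzyloxymethoxy)methyl]-7-methoxy-2,3-dihydrobenzofuran-5-carbaldehyde | O=Cc1cc(OC)c2c(c1)[C@H](COCOCc1ccccc1)[C@@H](c1ccc(OCc3ccccc3)c(OC)c1)O2 | intermediate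
15 | dimethyl succinate | COC(=O)CCC(=O)OC | starting material
16 | (E)-4-{(2S,3R)-2-[4-(benzyloxy)-3-methoxyphenyl]-3-[(benzyloxymethoxy)methyl]-7-methoxy-2,3-dihydrobenzofuran-5-yl}-3-(methoxycarbonyl)but-3-enoic acid | COC(=O)/C(=C/c1cc(OC)c2c(c1)[C@H](COCOCc1ccccc1)[C@@H](c1ccc(OCc3ccccc3)c(OC)c1)O2)CC(=O)O | intermediate
17 | (3R)-4-{(2S,3R)-2-[4-(benzyloxy)-3-methoxyphenyl]-3-[(benzyloxymethoxy)methyl]-7-methoxy-2,3-dihydrobenzofuran-5-yl}-3-(methoxycarbonyl)butanoic acid | COC(=O)[C@H](Cc1cc(OC)c2c(c1)[C@H](COCOCc1ccccc1)[C@@H](c1ccc(OCc3ccccc3)c(OC)c1)O2)CC(=O)O | intermediate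
18 | (3R)-4-{(2S,3R)-2-[4-(benzyloxy)-3-methoxyphenyl]-3-[(benzyloxymethoxy)methyl]-7-methoxy-2,3-dihydrobenzofuran-5-yl}-3-(hydroxymethyl)butanoic acid | OC[C@H](Cc1cc(OC)c2c(c1)[C@H](COCOCc1ccccc1)[C@@H](c1ccc(OCc3ccccc3)c(OC)c1)O2)CC(=O)O | intermediate (not isolated)
19 | (4R)-4-({(2S,3R)-2-[4-(benzyloxy)-3-methoxyphenyl]-3-[(benzyloxymethoxy)methyl]-7-methoxy-2,3-dihydrobenzofuran-5-yl}methyl)dihydrofuran-2(3H)-one | O=C1OC[C@H](Cc2cc(OC)c3c(c2)[C@H](COCOCc2ccccc2)[C@@H](c2ccc(OCc4ccccc4)c(OC)c2)O3)C1 | intermediate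
20 | 3-allyl-4-(benzyloxy)-5-methoxybenzaldehyde | C=CCc1cc(C=O)cc(OC)c1OCc1ccccc1 | intermediate
21 | 1-allyl-2-(benzyloxy)-5-(dimethoxymethyl)-3-methoxybenzene | C=CCc1cc(C(OC)OC)cc(OC)c1OCc1ccccc1 | intermediate
22 | (1S,2R)-1-[4-(benzyloxy)-3-methoxyphenyl]-2-[2-(benzyloxy)-5-(dimethoxymethyl)-3-methoxyphenyl]but-3-en-1-ol | COc1cc([C@@H](O)[C@H](C=C)c2cc(C(OC)OC)cc(OC)c2OCc2ccccc2)ccc1OCc1ccccc1 | intermediate
23 | (2R,3S)-3-[4-(benzyloxy)-3-methoxyphenyl]-2-[2-(benzyloxy)-5-(dimethoxymethyl)-3-methoxyphenyl]-3-hydroxypropanal | COc1cc([C@@H](O)[C@H](C=O)c2cc(C(OC)OC)cc(OC)c2OCc2ccccc2)ccc1OCc1ccccc1 | intermediate (not isolated)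
24 | (1S,2S)-1-[4-(benzyloxy)-3-methoxyphenyl]-2-[2-(benzyloxy)-5-(dimethoxymethyl)-3-methoxyphenyl]propane-1,3-diol | COc1cc([C@@H](O)[C@H](CO)c2cc(C(OC)OC)cc(OC)c2OCc2ccccc2)ccc1OCc1ccccc1 | intermediate
25 | 2-(benzyloxy)-1-{(1S,2S)-1-[4-(benzyloxy)-3-methoxyphenyl]-1,3-bis(benzyloxymethoxy)propan-2-yl}-5-(dimethoxymethyl)-3-methoxybenzene | COc1cc([C@@H](OCOCc2ccccc2)[C@H](COCOCc2ccccc2)c2cc(C(OC)OC)cc(OC)c2OCc2ccccc2)ccc1OCc1ccccc1 | intermediate (not isolated)
26 | 4-(benzyloxy)-3-{(1S,2S)-1-[4-(benzyloxy)-3-methoxyphenyl]-1,3-bis(benzyloxymethoxy)propan-2-yl}-5-methoxybenzaldehyde | COc1cc([C@@H](OCOCc2ccccc2)[C@H](COCOCc2ccccc2)c2cc(C=O)cc(OC)c2OCc2ccccc2)ccc1OCc1ccccc1 | intermediate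
27 | (4-(benzyloxy)-3-{(1S,2S)-1-[4-(benzyloxy)-3-methoxyphenyl]-1,3-bis(benzyloxymethoxy)propan-2-yl}-5-methoxyphenyl)methanol | COc1cc([C@@H](OCOCc2ccccc2)[C@H](COCOCc2ccccc2)c2cc(CO)cc(OC)c2OCc2ccccc2)ccc1OCc1ccccc1 | intermediate
28 | 2-(benzyloxy)-1-{(1S,2S)-1-[4-(benzyloxy)-3-methoxyphenyl]-1,3-bis(benzyloxymethoxy)propan-2-yl}-5-(bromomethyl)-3-methoxybenzene | COc1cc([C@@H](OCOCc2ccccc2)[C@H](COCOCc2ccccc2)c2cc(CBr)cc(OC)c2OCc2ccccc2)ccc1OCc1ccccc1 | intermediate
29 | hexa-protected target (three aryl benzyl ethers and three benzyloxymethyl ethers; 3R,4R lactone) | COc1cc([C@@H](OCOCc2ccccc2)[C@H](COCOCc2ccccc2)c2cc(C[C@H]3C(=O)OC[C@@H]3Cc3cc(OC)c4c(c3)[C@H](COCOCc3ccccc3)[C@@H](c3ccc(OCc5ccccc5)c(OC)c3)O4)cc(OC)c2OCc2ccccc2)ccc1OCc1ccccc1 | intermediate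
30 | CNP0186558.2 | COc1cc([C@@H](O)[C@H](CO)c2cc(C[C@H]3C(=O)OC[C@@H]3Cc3cc(OC)c4c(c3)[C@H](CO)[C@@H](c3ccc(O)c(OC)c3)O4)cc(OC)c2O)ccc1O | target

**Step count.** Total: 20 steps. Longest linear sequence: 13 steps (steps 1–11, 19, 20); steps 12–18 form the second branch from 3.

**Steps most likely to fail**

Step 5 (the same risk holds for its twin, step 14). Ring lithiation between the methoxy and acetal groups may compete with allylic deprotonation, and the ligand-controlled facial selectivity may erode with this hindered allyl unit. The fallback replaces carbanion chemistry by catalytic C–H borylation and allylboration. Setting out from 6, palladium-catalysed oxidative allylic C–H borylation (Pd2(dba)3 cat., B2pin2, N-fluorobenzenesulfonimide) would give (E)-2-[3-(5-(dimethoxymethyl)-2-fluoro-3-methoxyphenyl)allyl]-4,4,5,5-tetramethyl-1,3,2-dioxaborolane F1. Its allylboration of 7 under a chiral phosphoric acid ((S)-TRIP, the antipode being chosen for the 1S carbinol) should pass through the same chair transition state to 8, and acetal hydrolysis as in step 5 returns to the route at 9.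

Step 6. The addition–elimination may be slow on the electron-rich, doubly ortho-substituted ring, or the base may move the vinyl double bond into conjugation. The fallback closes the same O1–C7a bond by palladium-catalysed C–O coupling of an aryl triflate. Setting out from 3, Tf2O/pyridine gives 2-allyl-4-formyl-6-methoxyphenyl trifluoromethanesulfonate F2, and acetalisation gives 2-allyl-4-(dimethoxymethyl)-6-methoxyphenyl trifluoromethanesulfonate F3. The C–H borylation named above gives the (E)-cinnamyl pinacol boronate triflate F4, and phosphoric-acid-catalysed allylboration of 7 gives the (1S,2R)-homoallylic alcohol triflate F5. Buchwald–Hartwig etherification (Pd2(dba)3, 2-di-tert-butylphosphino-2′,4′,6′-triisopropylbiphenyl, Cs2CO3, toluene, 70 °C) then gives the cis-dihydrobenzofuran dimethyl acetal F6, and PPTS in wet acetone returns to the route at 10.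

Step 7. Ozone may over-oxidise the electron-rich rings, the C3 epimerisation may stay incomplete, or the borohydride may lose chemoselectivity and reduce the aryl aldehyde as well. The fallback uses dihydroxylation–periodate cleavage and a reduce-all, re-oxidise sequence. Setting out from 10, Lemieux–Johnson cleavage (OsO4 cat., NaIO4, 2,6-lutidine, dioxane/H2O) gives 11 and DBU gives 12. Excess NaBH4 reduces both formyl groups to [(2S,3R)-2-(4-(benzyloxy)-3-methoxyphenyl)-7-methoxy-2,3-dihydrobenzofuran-3,5-diyl]dimethanol F7, and MnO2 in CH2Cl2 should oxidise only the benzylic alcohol, returning to the route at 13.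

Further compounds
F1 | step 5 | (E)-2-[3-(5-(dimethoxymethyl)-2-fluoro-3-methoxyphenyl)allyl]-4,4,5,5-tetramethyl-1,3,2-dioxaborolane | COC(OC)c1cc(OC)c(F)c(/C=C/CB2OC(C)(C)C(C)(C)O2)c1
F2 | step 6 | 2-allyl-4-formyl-6-methoxyphenyl trifluoromethanesulfonate | C=CCc1cc(C=O)cc(OC)c1OS(=O)(=O)C(F)(F)F
F3 | step 6 | 2-allyl-4-(dimethoxymethyl)-6-methoxyphenyl trifluoromethanesulfonate | C=CCc1cc(C(OC)OC)cc(OC)c1OS(=O)(=O)C(F)(F)F
F4 | step 6 | 4-(dimethoxymethyl)-2-methoxy-6-[(E)-3-(4,4,5,5-tetramethyl-1,3,2-dioxaborolan-2-yl)prop-1-enyl]phenyl trifluoromethanesulfonate | COC(OC)c1cc(OC)c(OS(=O)(=O)C(F)(F)F)c(/C=C/CB2OC(C)(C)C(C)(C)O2)c1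
F5 | step 6 | 2-{(1S,2R)-1-[4-(benzyloxy)-3-methoxyphenyl]-1-hydroxybut-3-en-2-yl}-4-(dimethoxymethyl)-6-methoxyphenyl trifluoromethanesulfonate | COc1cc([C@@H](O)[C@H](C=C)c2cc(C(OC)OC)cc(OC)c2OS(=O)(=O)C(F)(F)F)ccc1OCc1ccccc1
F6 | step 6 | (2S,3R)-2-[4-(benzyloxy)-3-methoxyphenyl]-5-(dimethoxymethyl)-7-methoxy-3-vinyl-2,3-dihydrobenzofuran (cis) | COC(OC)c1cc(OC)c2c(c1)[C@@H](C=C)[C@@H](c1ccc(OCc3ccccc3)c(OC)c1)O2
F7 | step 7 | [(2S,3R)-2-(4-(benzyloxy)-3-methoxyphenyl)-7-methoxy-2,3-dihydrobenzofuran-3,5-diyl]dimethanol | OCc1cc(OC)c2c(c1)[C@H](CO)[C@@H](c1ccc(OCc3ccccc3)c(OC)c1)O2
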